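## Retrosynthetic overview
- The C ring is made last. A racemic 1,2-diarylcyclopropanol undergoes an oxidative 3→6 ring expansion: its C1–C2 bond breaks, the ortho phenol oxygen closes on C2, and a chiral copper catalyst sets 2S.
- The cyclopropanol comes from a Kulinkovich coupling of a ring A benzoate (supplies C4) with a ring B styrene (supplies C3 and C2).
- The ring B styrene comes from 4-iodophenol by double ortho-prenylation, acid closure of one prenyl onto the only OH, then vinylation.
- The ring A benzoate comes from resorcinol as its bis-THP ether by two directed lithiations (prenyl at C2, CO2Me at C4).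
- Ring order: dimethylchroman ring of ring B, then cyclopropane, then pyranone C ring.

Assumption: the sense of induction of the box ligand in step 8 is assigned by analogy. The mirror-image ligand is equally available, and 2S would be confirmed by circular dichroism.

## Route

Step 1
Reactants: 1 4-iodophenol; 2 1-bromo-3-methylbut-2-ene (prenyl bromide, 2.3 equiv)
Product: 3 4-iodo-2,6-bis(3-methylbut-2-en-1-yl)phenol
Conditions: KOH (2.3 equiv), H2O, 0 °C to rt, 24 h
Reagents that add atoms: none
Why: Ambident phenoxide alkylation: in water the hydrogen-bonded oxygen is shielded, so the soft allylic bromide attacks carbon, and with para blocked by iodine both ortho carbons are prenylated (ortho-C-allylation of a phenoxide, no stereocentre).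

Step 2
Reactants: 3 4-iodo-2,6-bis(3-methylbut-2-en-1-yl)phenol
Product: 4 6-iodo-2,2-dimethyl-8-(3-methylbut-2-en-1-yl)chromane
Conditions: Amberlyst 15 (cat.), CH2Cl2, rt
Reagents that add atoms: none
Why: Brønsted-acid intramolecular hydroalkoxylation (Markovnikov protonation to the tertiary cation, six-ring closure) uses up the only OH, so exactly one prenyl cyclises and the other survives.

Step 3
Reactants: 4 6-iodo-2,2-dimethyl-8-(3-methylbut-2-en-1-yl)chromane; 5 vinylmagnesium bromide (1.3 equiv)
Product: 6 6-ethenyl-2,2-dimethyl-8-(3-methylbut-2-en-1-yl)chromane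
Conditions: Pd(PPh3)4 (2 mol %), THF, 0 to 40 °C
Reagents that add atoms: none
Why: Kumada–Corriu coupling of a reactive aryl iodide; the substrate carries only ether and trisubstituted alkene groups, which are inert to the Grignard reagent.

Step 4
Reactants: 7 resorcinol
Product: 8 1,3-bis(tetrahydro-2H-pyran-2-yloxy)benzene
Conditions: DHP (3 equiv), PPTS (5 mol %), CH2Cl2, rt
Reagents that add atoms: 3,4-dihydro-2H-pyran, C1=COCCC1
Why: Acid-catalysed acetalisation (THP protection) masks both phenols and installs two ortho-directing groups that later come off under almost neutral conditions.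

Step 5
Reactants: 8 1,3-bis(tetrahydro-2H-pyran-2-yloxy)benzene; 2 1-bromo-3-methylbut-2-ene (1.2 equiv)
Product: 10 2-(3-methylbut-2-en-1-yl)-1,3-bis(tetrahydro-2H-pyran-2-yloxy)benzene, via 2-lithio arene 9 (not isolated)
Conditions: n-BuLi (1.1 equiv), THF, 0 °C to rt; CuI (10 mol %), 2, −78 °C to rt
Reagents that add atoms: none
Why: Directed ortho-metalation occurs at the carbon flanked by both acetal oxygens, and copper-assisted SN2 allylation at the unhindered CH2 of prenyl bromide gives the linear prenyl arene.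

Step 6
Reactants: 10 2-(3-methylbut-2-en-1-yl)-1,3-bis(tetrahydro-2H-pyran-2-yloxy)benzene; 11 methyl chloroformate (3 equiv)
Product: 13 methyl 3-(3-methylbut-2-en-1-yl)-2,4-bis(tetrahydro-2H-pyran-2-yloxy)benzoate, via 4-lithio arene 12 (not isolated)
Conditions: n-BuLi (1.2 equiv), TMEDA, THF, −20 to 0 °C; cannulated into 11, THF, −78 °C
Reagents that add atoms: none
Why: A second directed ortho-metalation can only go to the remaining position ortho to an OTHP group, and inverse addition into excess chloroformate (acylation of an aryllithium) stops at the ester.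

Step 7
Reactants: 13 methyl 3-(3-methylbut-2-en-1-yl)-2,4-bis(tetrahydro-2H-pyran-2-yloxy)benzoate; 6 6-ethenyl-2,2-dimethyl-8-(3-methylbut-2-en-1-yl)chromane (1.2 equiv)
Product: 16 4-{2-[2,2-dimethyl-8-(3-methylbut-2-en-1-yl)chroman-6-yl]-1-hydroxycyclopropyl}-2-(3-methylbut-2-en-1-yl)benzene-1,3-diol, via styrene titanacyclopropane 14 (not isolated), via bis-THP cyclopropanol 15 (not isolated)
Conditions: Ti(OiPr)4 (1.0 equiv), c-C5H9MgCl (3.5 equiv, added over 2 h), THF, rt; aq NH4Cl; crude, PPTS (10 mol %), MeOH, rt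
Reagents that add atoms: none
Why: Kulinkovich reaction in its alkene-exchange form: the cyclopentene titanacyclopropane swaps its alkene for the terminal styrene (prenyl alkenes do not exchange), 14 adds twice to the ester carbonyl to close the cyclopropanol, and PPTS/MeOH acetal exchange frees both phenols without opening the ring; the two new stereocentres form racemic (mainly aryl groups cis) and are erased or reset in step 8.

Step 8
Reactants: 16 4-{2-[2,2-dimethyl-8-(3-methylbut-2-en-1-yl)chroman-6-yl]-1-hydroxycyclopropyl}-2-(3-methylbut-2-en-1-yl)benzene-1,3-diol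
Product: 17 (2S)-2-[2,2-dimethyl-8-(3-methylbut-2-en-1-yl)chroman-6-yl]-7-hydroxy-8-(3-methylbut-2-en-1-yl)chroman-4-one
Conditions: Cu(MeCN)4PF6 (10 mol %), (S,S)-tBu-box (12 mol %), PhCO3tBu (1.1 equiv), acetone, 0 °C, Ar
Reagents that add atoms: none
Why: Proposed new method: monovalent copper splits the perester into tBuO• and a divalent copper benzoate, tBuO• abstracts a phenolic H (both OH groups place spin on the ring carbon that bears the carbinol), the strained C1–C2 bond breaks by β-scission to the aryl ketone plus a secondary benzylic radical, the new 2-acylphenoxide chelates the box-bound divalent copper, the tethered radical is captured face-selectively to an alkyl trivalent copper phenoxide and C–O reductive elimination closes O1–C2, so the three cyclopropane carbons end as C4, C3 and C2 of the six-membered pyranone (3→6 ring expansion) and the racemic cyclopropanol converges on the 2S centre under ligand control; closest known reaction types are the copper-catalysed ring-opening cross-coupling of cyclopropanols through β-keto alkyl radicals and the enantioselective Kharasch–Sosnovsky type radical-relay C–O coupling.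

## Compound list
1 | 4-iodophenol | Oc1ccc(I)cc1 | starting material
2 | 1-bromo-3-methylbut-2-ene (prenyl bromide) | CC(C)=CCBr | starting material
3 | 4-iodo-2,6-bis(3-methylbut-2-en-1-yl)phenol | CC(C)=CCc1cc(I)cc(CC=C(C)C)c1O | intermediate
4 | 6-iodo-2,2-dimethyl-8-(3-methylbut-2-en-1-yl)chromane | CC(C)=CCc1cc(I)cc2c1OC(C)(C)CC2 | intermediate
5 | vinylmagnesium bromide | C=C[Mg]Br | starting material
6 | 6-ethenyl-2,2-dimethyl-8-(3-methylbut-2-en-1-yl)chromane | CC(C)=CCc1cc(C=C)cc2c1OC(C)(C)CC2 | intermediate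
7 | resorcinol (benzene-1,3-diol) | Oc1cccc(O)c1 | starting material
8 | 1,3-bis(tetrahydro-2H-pyran-2-yloxy)benzene (acetal carbons: mixture) | c1cc(OC2CCCCO2)cc(OC2CCCCO2)c1 | intermediate
9 | [2,6-bis(tetrahydro-2H-pyran-2-yloxy)phenyl]lithium | [Li]c1c(OC2CCCCO2)cccc1OC1CCCCO1 | intermediate
10 | 2-(3-methylbut-2-en-1-yl)-1,3-bis(tetrahydro-2H-pyran-2-yloxy)benzene | CC(C)=CCc1c(OC2CCCCO2)cccc1OC1CCCCO1 | intermediate
11 | methyl chloroformate | COC(=O)Cl | starting material
12 | [3-(3-methylbut-2-en-1-yl)-2,4-bis(tetrahydro-2H-pyran-2-yloxy)phenyl]lithium | CC(C)=CCc1c(OC2CCCCO2)ccc([Li])c1OC1CCCCO1 | intermediate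
13 | methyl 3-(3-methylbut-2-en-1-yl)-2,4-bis(tetrahydro-2H-pyran-2-yloxy)benzoate | COC(=O)c1ccc(OC2CCCCO2)c(CC=C(C)C)c1OC1CCCCO1 | intermediate
14 | 2-[2,2-dimethyl-8-(3-methylbut-2-en-1-yl)chroman-6-yl]-1,1-diisopropoxytitanacyclopropane | CC(C)O[Ti]1(OC(C)C)CC1c1cc(CC=C(C)C)c2OC(C)(C)CCc2c1 | intermediate
15 | 2-[2,2-dimethyl-8-(3-methylbut-2-en-1-yl)chroman-6-yl]-1-[3-(3-methylbut-2-en-1-yl)-2,4-bis(tetrahydro-2H-pyran-2-yloxy)phenyl]cyclopropan-1-ol (racemic, stereoisomer mixture) | CC(C)=CCc1cc(C3CC3(O)c4ccc(OC5CCCCO5)c(CC=C(C)C)c4OC5CCCCO5)cc2c1OC(C)(C)CC2 | intermediate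
16 | 4-{2-[2,2-dimethyl-8-(3-methylbut-2-en-1-yl)chroman-6-yl]-1-hydroxycyclopropyl}-2-(3-methylbut-2-en-1-yl)benzene-1,3-diol (racemic, mainly aryl groups cis) | CC(C)=CCc1cc(C3CC3(O)c4ccc(O)c(CC=C(C)C)c4O)cc2c1OC(C)(C)CC2 | intermediate
17 | (2S)-2-[2,2-dimethyl-8-(3-methylbut-2-en-1-yl)chroman-6-yl]-7-hydroxy-8-(3-methylbut-2-en-1-yl)chroman-4-one | CC(C)=CCc1cc([C@@H]2CC(=O)c3ccc(O)c(CC=C(C)C)c3O2)cc2c1OC(C)(C)CC2 | target

## Step count and risks
Total step count: 8. Longest linear sequence: 5 (steps 1, 2, 3, 7, 8 or steps 4, 5, 6, 7, 8).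

**Step 8 (proposed new step).**
- Risks:
  - The para-alkoxybenzyl radical may be oxidised outside the copper sphere to the cation. That would give racemic closure or loss of a proton to the chalcone.
  - Benzoate may be transferred instead of the phenoxide.
  - The electron-rich resorcinol may be over-oxidised.
- Fallback: known chemistry that sets out from 4 and 12 and comes back at 17.
  - Iodide 4 is treated with n-BuLi, then B(OiPr)3, then aqueous acid. This gives [2,2-dimethyl-8-(3-methylbut-2-en-1-yl)chroman-6-yl]boronic acid F1.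
  - Aryllithium 12 is quenched with N-methoxy-N-methylacetamide to give 1-[3-(3-methylbut-2-en-1-yl)-2,4-bis(tetrahydro-2H-pyran-2-yloxy)phenyl]ethan-1-one F2.
  - PPTS/MeOH frees 1-[2,4-dihydroxy-3-(3-methylbut-2-en-1-yl)phenyl]ethan-1-one F3.
  - Short heating with DMF dimethyl acetal gives (E)-1-[2,4-dihydroxy-3-(3-methylbut-2-en-1-yl)phenyl]-3-(dimethylamino)prop-2-en-1-one F4.
  - F4 closes on silica or in AcOH to 7-hydroxy-8-(3-methylbut-2-en-1-yl)-4H-chromen-4-one F5.
  - The established asymmetric conjugate addition of arylboronic acids to chromones then joins F1 and F5 to give 17 directly. Conditions: Pd(OCOCF3)2, (R)-t-BuPyOx (hand assigned from the cyclic-enone model), NH4PF6, H2O, ClCH2CH2Cl, 60 °C.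

**Step 7.**
- Risks: alkene exchange on titanium may be slow, and the electron-rich, ortho-substituted benzoate may react sluggishly, so that ester reduction or styrene oligomers result.
- Fallback: sets out from 6 and comes back at 14.
  - 9-BBN (selective for the terminal alkene), then NaBO3·4H2O, gives 2-[2,2-dimethyl-8-(3-methylbut-2-en-1-yl)chroman-6-yl]ethan-1-ol F6.
  - CBr4/PPh3 gives 6-(2-bromoethyl)-2,2-dimethyl-8-(3-methylbut-2-en-1-yl)chromane F7.
  - Mg in THF gives {2-[2,2-dimethyl-8-(3-methylbut-2-en-1-yl)chroman-6-yl]ethyl}magnesium bromide F8.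
  - Two equivalents of F8 with Ti(OiPr)4 form a dialkyltitanium that loses one alkyl as the ethylarene by β-hydride transfer. This delivers titanacyclopropane 14 directly (classical Kulinkovich reaction, no alkene exchange), and 14 then reacts with 13 as in step 7.

**Step 6.**
- Risk: n-BuLi may deprotonate the benzylic-allylic CH2 of the prenyl group (lateral lithiation) instead of the ring.
- Fallback: sets out from 7 and comes back at 13. The carboxyl carbon goes in first by electrophilic substitution.
  - Kolbe–Schmitt carboxylation (KHCO3, CO2, H2O, reflux) gives 2,4-dihydroxybenzoic acid F9.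
  - MeOH/H2SO4 gives methyl 2,4-dihydroxybenzoate F10.
  - C-prenylation with 2 (KOH, MeOH–H2O, 0 °C) at the doubly activated C3 gives methyl 2,4-dihydroxy-3-(3-methylbut-2-en-1-yl)benzoate F11.
  - DHP/PPTS (CH2Cl2, reflux) returns to 13.

## Further compounds
F1 | step 8 | [2,2-dimethyl-8-(3-methylbut-2-en-1-yl)chroman-6-yl]boronic acid | CC(C)=CCc1cc(B(O)O)cc2c1OC(C)(C)CC2
F2 | step 8 | 1-[3-(3-methylbut-2-en-1-yl)-2,4-bis(tetrahydro-2H-pyran-2-yloxy)phenyl]ethan-1-one | CC(=O)c1ccc(OC2CCCCO2)c(CC=C(C)C)c1OC1CCCCO1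
F3 | step 8 | 1-[2,4-dihydroxy-3-(3-methylbut-2-en-1-yl)phenyl]ethan-1-one | CC(=O)c1ccc(O)c(CC=C(C)C)c1O
F4 | step 8 | (E)-1-[2,4-dihydroxy-3-(3-methylbut-2-en-1-yl)phenyl]-3-(dimethylamino)prop-2-en-1-one | CN(C)/C=C/C(=O)c1ccc(O)c(CC=C(C)C)c1O
F5 | step 8 | 7-hydroxy-8-(3-methylbut-2-en-1-yl)-4H-chromen-4-one | CC(C)=CCc1c(O)ccc2c(=O)ccoc12
F6 | step 7 | 2-[2,2-dimethyl-8-(3-methylbut-2-en-1-yl)chroman-6-yl]ethan-1-ol | CC(C)=CCc1cc(CCO)cc2c1OC(C)(C)CC2
F7 | step 7 | 6-(2-bromoethyl)-2,2-dimethyl-8-(3-methylbut-2-en-1-yl)chromane | CC(C)=CCc1cc(CCBr)cc2c1OC(C)(C)CC2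
F8 | step 7 | {2-[2,2-dimethyl-8-(3-methylbut-2-en-1-yl)chroman-6-yl]ethyl}magnesium bromide | CC(C)=CCc1cc(CC[Mg]Br)cc2c1OC(C)(C)CC2
F9 | step 6 | 2,4-dihydroxybenzoic acid | O=C(O)c1ccc(O)cc1O
F10 | step 6 | methyl 2,4-dihydroxybenzoate | COC(=O)c1ccc(O)cc1O
F11 | step 6 | methyl 2,4-dihydroxy-3-(3-methylbut-2-en-1-yl)benzoate | COC(=O)c1ccc(O)c(CC=C(C)C)c1O
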